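**Retrosynthetic overview**
1. The strategy rests on the butenolide ring (O, C1′–C4′) and its (Z)-exocyclic C4′=C15 alkene, which together are the cyclised form of a (Z)-2-en-4-ynoic acid. Cutting C3′–C4′ and O–C4′ gives terminal (E)-enyne 17 (C4′ as the alkyne CH) and (Z)-3-iodobut-2-enoic acid 19.
2. In 17 the C18 aldehyde comes from a nitrile, the nitrile from an oxime, and the oxime from photolysis of the 6α-nitrite (hydrogen transfer from the peri 4α-methyl, which sets C4). The enyne comes from the (E)-enal, which comes from the (E)-enoate made by olefination of C13 methyl ketone 2.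
3. The 8α-OH/8β-methyl pair comes from hydride opening of the 8α,17-epoxide; ketone 2 comes from permanganate degradation of larixol 1; 19 comes from but-2-ynoic acid 18.
4. Ring order: rings A and B (the decalin) are taken intact from larixol; the butenolide ring is closed last, in the key step; the final step only removes the 6-O-triethylsilyl group.

Key step: step 13

Numbering: labdane numbering for core and chain (C18 = 4α carbon, C19 = 4β-methyl, C20 on C10, C17 on C8, C16 on C13); butenolide carbons C1′ (C=O), C2′, C3′ (methyl-bearing), C4′ (ylidene carbon).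

Remark (assumption): larixol is taken as a commercial natural-product starting material. The target is taken in the open 6α-hydroxy-18-aldehyde form drawn; if it equilibrates with its 6α,18-lactol, the last step delivers that equilibrium.

**Route**

Step 1
Reactants: 1 larixol
Product: 2 6α-hydroxy-14,15-dinorlabd-8(17)-en-13-one
Conditions: KMnO4, BnEt3NCl (cat.), CH2Cl2/H2O, 0 °C
Reagents that add atoms: none
Why: Permanganate degradation of a tertiary vinyl carbinol (dihydroxylation of the monosubstituted alkene, then glycol and ketol cleavage) removes C14 and C15 and leaves the C13 methyl ketone, while the hindered 8(17)-methylidene and the secondary 6-OH should react more slowly at 0 °C, as is usual for manool-type side chains.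

Step 2
Reactants: 2 6α-hydroxy-14,15-dinorlabd-8(17)-en-13-one; 3 triethyl phosphonoacetate
Product: 4 ethyl (13E)-6α-hydroxylabda-8(17),13-dien-15-oate
Conditions: NaH, THF, 0 °C to reflux; chromatographic removal of the (13Z)-ester
Reagents that add atoms: none
Why: Horner–Wadsworth–Emmons olefination of the methyl ketone with the stabilised phosphonate anion should favour the (13E)-enoate (ester trans to the larger C12 chain), and the 6-OH is not acidic enough to interfere.

Step 3
Reactants: 4 ethyl (13E)-6α-hydroxylabda-8(17),13-dien-15-oate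
Product: 5 ethyl (13E)-8α,17-epoxy-6α-hydroxylabd-13-en-15-oate
Conditions: mCPBA, CH2Cl2, 0 °C
Reagents that add atoms: mCPBA, OOC(=O)c1cccc(Cl)c1
Why: Prilezhaev epoxidation picks the electron-rich 1,1-disubstituted 8(17)-alkene over the deactivated enoate and should come from the α face, because the β face of C8 is screened by the axial C20 methyl and the 6α-OH can hydrogen-bond the peracid on the α side; this sets C8.

Step 4
Reactants: 5 ethyl (13E)-8α,17-epoxy-6α-hydroxylabd-13-en-15-oate
Product: 6 (13E)-labd-13-ene-6α,8α,15-triol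
Conditions: LiAlH4, THF, 0 °C, then reflux
Reagents that add atoms: none
Why: LiAlH4 reduces the enoate 1,2 to the allylic alcohol at 0 °C and then opens the spiro-epoxide by SN2 attack of hydride at the primary C17, which turns C17 into the 8β-methyl and keeps the 8α-oxygen set in step 3.

Step 5
Reactants: 6 (13E)-labd-13-ene-6α,8α,15-triol
Product: 7 (13E)-6α,8α-dihydroxylabd-13-en-15-al
Conditions: MnO2 (activated), CH2Cl2, rt
Reagents that add atoms: none
Why: Allylic oxidation with MnO2 touches only the primary allylic alcohol (secondary 6-OH and tertiary 8-OH are inert) and is neutral, so the (13E) geometry of the enal should be kept.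

Step 6
Reactants: 7 (13E)-6α,8α-dihydroxylabd-13-en-15-al
Product: 8 core (E)-enyne 6α,8α-diol (chain HC≡C–CH=C(CH3)–CH2CH2– on C9; C15 is the internal alkyne carbon, C4′ the terminal one)
Conditions: Me3SiCHN2, LiN(i-Pr)2 (excess), THF, −78 °C to rt
Reagents that add atoms: trimethylsilyldiazomethane, C[Si](C)(C)C=[N+]=[N-]
Why: Colvin–Shioiri homologation (addition of lithiated trimethylsilyldiazomethane to the aldehyde, Peterson elimination, loss of N2 and 1,2-hydrogen shift of the alkylidene carbene) gives the terminal alkyne; excess reagent covers the two hydroxyl groups, the low temperature guards the enal geometry, and the methanolic Ohira–Bestmann variant is avoided because enals tend to add methanol under it.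

Step 7
Reactants: 8 core (E)-enyne 6α,8α-diol
Product: 9 6-O-nitrite of 8 (used crude)
Conditions: NOCl (1.1 equiv), pyridine, −30 °C
Reagents that add atoms: nitrosyl chloride, ClN=O
Why: O-Nitrosation in pyridine is fast at the equatorial secondary 6α-OH and slow at the tertiary 8α-OH, which is flanked by the axial C17 methyl and the C9 substituent, so one equivalent should give the 6-mononitrite; the enyne is not nucleophilic enough to compete.

Step 8
Reactants: 9 6-O-nitrite of 8
Product: 11 (E)-18-oxime of the enyne 6α,8α-diol (4α-CH=NOH), via C18-nitroso compound 10 (not isolated)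
Conditions: hν (350 nm, Pyrex), toluene, 10 °C, Ar; then i-PrOH, reflux
Reagents that add atoms: none
Why: Barton nitrite photolysis, in which the equatorial 6α-alkoxyl radical sits in a peri (syn-pentane-like) relation to the equatorial 4α-methyl, abstracts its hydrogen through a six-membered transition state, the C18 radical recombines with NO and the nitroso dimer tautomerises to the oxime on heating; this differentiates the geminal methyls and sets C4 (the axial 4β-methyl and the β-face C20 and C17 methyls are out of reach), and only the nitrite absorbs at 350 nm.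

Step 9
Reactants: 11 (E)-18-oxime of the enyne 6α,8α-diol
Product: 13 6-O-triethylsilyl 18-oxime, via O,O-bis(triethylsilyl) compound 12 (not isolated)
Conditions: Et3SiCl, imidazole, 4-dimethylaminopyridine (cat.), DMF, rt to 40 °C; then K2CO3 (cat.), MeOH, 0 °C
Reagents that add atoms: chlorotriethylsilane, CC[Si](Cl)(CC)CC
Why: Silylation takes the secondary 6-OH and the oxime OH but not the hindered tertiary 8-OH, and brief methanolysis then cleaves only the far more labile N–O–Si bond (oximate is the better leaving group).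

Step 10
Reactants: 13 6-O-triethylsilyl 18-oxime
Product: 15 6-O-triethylsilyl 18-nitrile (4α-C≡N, enyne chain, free 8α-OH), via oxime O-carbonylimidazole 14 (not isolated)
Conditions: 1,1′-carbonyldiimidazole, CH2Cl2, rt
Reagents that add atoms: none
Why: Dehydration of the aldoxime (O-acylation, then E2 loss of imidazole and CO2) gives the nitrile as a hydride-unmaskable aldehyde surrogate, while the tertiary alcohol, the silyl ether and the terminal alkyne are inert.

Step 11
Reactants: 15 6-O-triethylsilyl 18-nitrile
Product: 17 fragment 1 (core (E)-enyne, 6-O-triethylsilyl ether, 18-aldehyde), via C18 aldimine 16 (not isolated)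
Conditions: i-Bu2AlH, toluene, −78 to 0 °C; then aq. KNaC4H4O6 (potassium sodium tartrate), SiO2
Reagents that add atoms: water, O
Why: Partial reduction of the non-enolisable neopentyl nitrile with i-Bu2AlH stops at the N-aluminio aldimine, which is hydrolysed on work-up to the aldehyde; the alcohol is only deprotonated, the terminal alkyne is not hydroaluminated at or below 0 °C, and with O6 already silylated no lactol can form.

Step 12
Reactants: 18 but-2-ynoic acid
Product: 19 fragment 2, (Z)-3-iodobut-2-enoic acid
Conditions: NaI, AcOH, 110 °C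
Reagents that add atoms: sodium iodide, [Na+].[I-]
Why: Hydroiodination of the ynoic acid by conjugate anti addition of HI puts iodine at C3 trans to the incoming proton, that is cis to the carboxyl group, giving the (Z)-iodoacid.

Step 13
Reactants: 17 fragment 1; 19 fragment 2
Product: 21 6-O-triethylsilyl ether of the target, via (Z)-enynoic acid 20 (not isolated)
Conditions: Pd(PPh3)2Cl2 (5 mol %), CuI (10 mol %), Et3N, MeCN, rt, Ar
Reagents that add atoms: none
Why: Zerovalent palladium, formed in situ from Pd(PPh3)2Cl2, inserts into the C3′–I bond of the carboxylate of 19 with retention of the Z geometry, the copper acetylide of 17 transmetalates and reductive elimination forms C3′–C4′ to give (Z)-enynoic acid 20. Divalent palladium (or CuI) then coordinates the alkyne and the cis-disposed carboxylate attacks the proximal carbon C4′ anti to the metal, closing the butenolide ring in the 5-exo-dig mode (O–C4′), and protonolysis of the vinyl–metal bond releases 21. The closest known reaction type is the tandem Sonogashira coupling–lactonisation of (Z)-3-iodoalkenoic acids with terminal alkynes, which gives (Z)-γ-ylidenebutenolides. No stereocentre is created; the new C4′=C15 alkene is Z because carboxylate and proton add anti across the alkyne, which leaves C14 cis to the ring oxygen. The step needs exo (five-membered) over endo (2-pyranone) closure and no alkyne homocoupling: the first is secured by the short reach of the cis-carboxylate to the proximal alkyne carbon under amine-buffered Pd/Cu catalysis, the second by excluding oxygen. The non-enolisable C18 aldehyde, the tertiary 8-OH, the silyl ether and the (13E)-alkene see only triethylamine at room temperature and should survive.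

Step 14
Reactants: 21 6-O-triethylsilyl ether of the target
Product: 22 target (CNP0278517.1)
Conditions: HF·pyridine, pyridine, THF, 0 °C to rt
Reagents that add atoms: none
Why: Fluoride-mediated cleavage of the secondary triethylsilyl ether with pyridine-buffered HF·pyridine is mild enough that the ylidenebutenolide, the aldehyde, the tertiary alcohol and the (E)-alkene should be untouched.

**Compound list**
1 | larixol ((13S)-labda-8(17),14-diene-6α,13-diol) | C=C[C@@](C)(O)CC[C@@H]1[C@@]2(C)CCCC(C)(C)[C@@H]2[C@@H](O)CC1=C | starting material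
2 | 6α-hydroxy-14,15-dinorlabd-8(17)-en-13-one | CC(=O)CC[C@@H]1[C@@]2(C)CCCC(C)(C)[C@@H]2[C@@H](O)CC1=C | intermediate
3 | triethyl phosphonoacetate | CCOC(=O)CP(=O)(OCC)OCC | starting material
4 | ethyl (13E)-6α-hydroxylabda-8(17),13-dien-15-oate | CCOC(=O)/C=C(\C)CC[C@@H]1[C@@]2(C)CCCC(C)(C)[C@@H]2[C@@H](O)CC1=C | intermediate
5 | ethyl (13E)-8α,17-epoxy-6α-hydroxylabd-13-en-15-oate | CCOC(=O)/C=C(\C)CC[C@@H]1[C@@]2(C)CCCC(C)(C)[C@@H]2[C@@H](O)C[C@]13CO3 | intermediate
6 | (13E)-labd-13-ene-6α,8α,15-triol | OC/C=C(\C)CC[C@@H]1[C@@]2(C)CCCC(C)(C)[C@@H]2[C@@H](O)C[C@@]1(C)O | intermediate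
7 | (13E)-6α,8α-dihydroxylabd-13-en-15-al | O=C/C=C(\C)CC[C@@H]1[C@@]2(C)CCCC(C)(C)[C@@H]2[C@@H](O)C[C@@]1(C)O | intermediate
8 | core (E)-enyne 6α,8α-diol | C#C/C=C(\C)CC[C@@H]1[C@@]2(C)CCCC(C)(C)[C@@H]2[C@@H](O)C[C@@]1(C)O | intermediate
9 | 6-O-nitrite of 8 | C#C/C=C(\C)CC[C@@H]1[C@@]2(C)CCCC(C)(C)[C@@H]2[C@@H](ON=O)C[C@@]1(C)O | intermediate
10 | C18-nitroso compound (4α-CH2N=O; monomer shown, present as its dimer) | C#C/C=C(\C)CC[C@@H]1[C@@]2(C)CCC[C@@](C)(CN=O)[C@@H]2[C@@H](O)C[C@@]1(C)O | intermediate
11 | (E)-18-oxime of the enyne 6α,8α-diol | C#C/C=C(\C)CC[C@@H]1[C@@]2(C)CCC[C@@](C)(/C=N/O)[C@@H]2[C@@H](O)C[C@@]1(C)O | intermediate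
12 | O,O-bis(triethylsilyl) compound (6-O-silyl ether, oxime O-silyl ether) | C#C/C=C(\C)CC[C@@H]1[C@@]2(C)CCC[C@@](C)(/C=N/O[Si](CC)(CC)CC)[C@@H]2[C@@H](O[Si](CC)(CC)CC)C[C@@]1(C)O | intermediate
13 | 6-O-triethylsilyl 18-oxime | C#C/C=C(\C)CC[C@@H]1[C@@]2(C)CCC[C@@](C)(/C=N/O)[C@@H]2[C@@H](O[Si](CC)(CC)CC)C[C@@]1(C)O | intermediate
14 | oxime O-(imidazol-1-ylcarbonyl) derivative of 13 | C#C/C=C(\C)CC[C@@H]1[C@@]2(C)CCC[C@@](C)(/C=N/OC(=O)n3ccnc3)[C@@H]2[C@@H](O[Si](CC)(CC)CC)C[C@@]1(C)O | intermediate
15 | 6-O-triethylsilyl 18-nitrile | C#C/C=C(\C)CC[C@@H]1[C@@]2(C)CCC[C@@](C)(C#N)[C@@H]2[C@@H](O[Si](CC)(CC)CC)C[C@@]1(C)O | intermediate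
16 | C18 aldimine | C#C/C=C(\C)CC[C@@H]1[C@@]2(C)CCC[C@@](C)(C=N)[C@@H]2[C@@H](O[Si](CC)(CC)CC)C[C@@]1(C)O | intermediate
17 | fragment 1: core (E)-enyne, 6-O-triethylsilyl ether, 18-aldehyde | C#C/C=C(\C)CC[C@@H]1[C@@]2(C)CCC[C@@](C)(C=O)[C@@H]2[C@@H](O[Si](CC)(CC)CC)C[C@@]1(C)O | intermediate
18 | but-2-ynoic acid | CC#CC(=O)O | starting material
19 | fragment 2: (Z)-3-iodobut-2-enoic acid | C/C(I)=C/C(=O)O | intermediate
20 | (Z)-enynoic acid (coupling product before lactonisation) | OC(=O)/C=C(/C)C#C/C=C(\C)CC[C@@H]1[C@@]2(C)CCC[C@@](C)(C=O)[C@@H]2[C@@H](O[Si](CC)(CC)CC)C[C@@]1(C)O | intermediate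
21 | 6-O-triethylsilyl ether of the target | CC1=CC(=O)O/C1=C\C=C(/C)CC[C@@H]1[C@@]2(C)CCC[C@@](C)(C=O)[C@@H]2[C@@H](O[Si](CC)(CC)CC)C[C@@]1(C)O | intermediate
22 | target CNP0278517.1 | CC1=CC(=O)O/C1=C\C=C(/C)CC[C@@H]1[C@@]2(C)CCC[C@@](C)(C=O)[C@@H]2[C@@H](O)C[C@@]1(C)O | target

**Step count**
Total: 14 steps. Longest linear sequence: 13 steps (steps 1–11, 13, 14 from larixol); step 12 makes fragment 2.

**Steps most likely to fail, with fallbacks**

Step 8 (nitrite photolysis). Hydrogen transfer from C18 may be outrun by reactions at the conjugated enyne (radical or nitrosyl addition, E/Z scrambling of the 13-ene), so that C18 is not functionalised cleanly. The fallback moves the photolysis ahead of the enyne; it sets out from triol 6 and comes back at nitrile 15. Ac2O (1 equiv) in pyridine at 0 °C acetylates only the primary allylic hydroxyl to give 15-O-acetyl triol F1. NOCl in pyridine gives its 6-nitrite F2, and photolysis followed by heating in i-PrOH gives the 18-oxime acetate F3. Cu(OAc)2 (cat.) in refluxing MeCN dehydrates the aldoxime to hydroxy nitrile acetate F4 (no alkyne is present at this stage). Et3SiCl and imidazole give 6-O-triethylsilyl nitrile acetate F5, K2CO3 in MeOH frees allylic alcohol F6, and MnO2 gives nitrile enal F7. Me3SiCHN2 with LiN(i-Pr)2 then gives 15.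

Step 13 (key step). Endo closure to the 2-pyranone or oxidative dimerisation of the alkyne may compete with the cascade. The fallback separates the two bond formations; it sets out from 17 and 19 and comes back at 21. Acid 19 is esterified (MeI, K2CO3, DMF) to methyl (Z)-3-iodobut-2-enoate F8. Coupling with 17 (Pd(PPh3)2Cl2, CuI, Et3N) gives methyl (Z)-enynoate F9, which cannot cyclise. LiOH in THF/H2O gives acid 20, now isolated. AgNO3 (cat.) in acetone then closes the butenolide 5-exo-dig to 21; silver-catalysed lactonisation of (Z)-2-en-4-ynoic acids is known to favour the (Z)-ylidenebutenolide.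

Step 2 (olefination). E/Z selectivity at the methyl ketone may be insufficient and the isomers hard to separate. The fallback builds the trisubstituted alkene by stereospecific syn-carbometalation; it sets out from ketone 2 and comes back at ester 4. Et3SiCl and imidazole give 6-O-triethylsilyl ketone F10. LiN(i-Pr)2, ClP(O)(OEt)2, then more LiN(i-Pr)2 (enol phosphate elimination) give terminal alkyne F11. AlMe3 with Cp2ZrCl2 (cat.) in CH2Cl2 adds methyl and aluminium syn across the alkyne, and ClCO2Et traps the alkenylalane with retention to give (13E)-enoate silyl ether F12 as one geometric isomer. Bu4NF in THF returns 4.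

**Further compounds**
F1 | step 8 | 15-O-acetyl triol ((13E)-15-acetoxylabd-13-ene-6α,8α-diol) | CC(=O)OC/C=C(\C)CC[C@@H]1[C@@]2(C)CCCC(C)(C)[C@@H]2[C@@H](O)C[C@@]1(C)O
F2 | step 8 | 6-nitrite of F1 | CC(=O)OC/C=C(\C)CC[C@@H]1[C@@]2(C)CCCC(C)(C)[C@@H]2[C@@H](ON=O)C[C@@]1(C)O
F3 | step 8 | 18-oxime acetate | CC(=O)OC/C=C(\C)CC[C@@H]1[C@@]2(C)CCC[C@@](C)(/C=N/O)[C@@H]2[C@@H](O)C[C@@]1(C)O
F4 | step 8 | hydroxy nitrile acetate | CC(=O)OC/C=C(\C)CC[C@@H]1[C@@]2(C)CCC[C@@](C)(C#N)[C@@H]2[C@@H](O)C[C@@]1(C)O
F5 | step 8 | 6-O-triethylsilyl nitrile acetate | CC(=O)OC/C=C(\C)CC[C@@H]1[C@@]2(C)CCC[C@@](C)(C#N)[C@@H]2[C@@H](O[Si](CC)(CC)CC)C[C@@]1(C)O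
F6 | step 8 | 6-O-triethylsilyl nitrile allylic alcohol | OC/C=C(\C)CC[C@@H]1[C@@]2(C)CCC[C@@](C)(C#N)[C@@H]2[C@@H](O[Si](CC)(CC)CC)C[C@@]1(C)O
F7 | step 8 | 6-O-triethylsilyl nitrile enal | O=C/C=C(\C)CC[C@@H]1[C@@]2(C)CCC[C@@](C)(C#N)[C@@H]2[C@@H](O[Si](CC)(CC)CC)C[C@@]1(C)O
F8 | step 13 | methyl (Z)-3-iodobut-2-enoate | C/C(I)=C/C(=O)OC
F9 | step 13 | methyl (Z)-enynoate (methyl ester of 20) | COC(=O)/C=C(/C)C#C/C=C(\C)CC[C@@H]1[C@@]2(C)CCC[C@@](C)(C=O)[C@@H]2[C@@H](O[Si](CC)(CC)CC)C[C@@]1(C)O
F10 | step 2 | 6-O-triethylsilyl ketone (silyl ether of 2) | CC(=O)CC[C@@H]1[C@@]2(C)CCCC(C)(C)[C@@H]2[C@@H](O[Si](CC)(CC)CC)CC1=C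
F11 | step 2 | terminal alkyne (6-O-triethylsilyl, chain HC≡C–CH2CH2– on C9) | C#CCC[C@@H]1[C@@]2(C)CCCC(C)(C)[C@@H]2[C@@H](O[Si](CC)(CC)CC)CC1=C
F12 | step 2 | ethyl (13E)-6α-(triethylsilyloxy)labda-8(17),13-dien-15-oate | CCOC(=O)/C=C(\C)CC[C@@H]1[C@@]2(C)CCCC(C)(C)[C@@H]2[C@@H](O[Si](CC)(CC)CC)CC1=C
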